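The route rests on cleaving the C6–CH3 bond of the 1,2-dioxane (ring C: O1, O2, C3–C6) and adding that methyl last. In one operation AlMe3 should ionise a 6-methoxy-1,2-dioxane to a planar peroxycarbenium ion and return CH3 along the axial path, forming the C6–CH3 bond and the quaternary peroxy stereocentre from either C6 epimer. The feature exploited is that C6 carries an axial methyl cis to the equatorial C3 propanoic acid arm, with the CH2CH2 tether equatorial. The precursor is the complete skeleton minus this methyl: a peroxyketal made from a ketone that links a pulegone-derived decalin ethyl unit (rings A and B) to an aldol-derived chain.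

Key step: step 21

Remark: centres that are destroyed later (in 7, 11, 29, 33, 34) are carried as epimer mixtures without a descriptor; decalin atoms use terpenoid numbering (ring A = C1–C5, C10; ring B = C5–C10; C4 gem-dimethyl, C5 ring-fusion CH, C8 CH(CH3), C9 quaternary), dioxane atoms are O1, O2, C3–C6, and "Dec" in names means (1R,2R,4aS)-1,2,5,5-tetramethyl-1,2,3,4,4a,5,6,7-octahydronaphthalen-1-yl.

**Decalin fragment**

Step 1
Reactants: 1 (R)-(+)-pulegone; 2 2-(2-bromoethyl)-1,3-dioxolane
Product: 5 (2S,5R)-2-[4-(1,3-dioxolan-2-yl)-2-methylbutan-2-yl]-5-methylcyclohexan-1-one (trans keto acetal), via Grignard reagent 3 (not isolated), via silyl enol ether 4 (not isolated)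
Conditions: 2, Mg, THF, 25 °C; then 1, CuBr·SMe2 (10 mol%), Me3SiCl, THF, −78 → −30 °C; then KOH, EtOH/H2O, reflux
Reagents that add atoms: none
Why: Copper-catalysed conjugate addition of the Grignard reagent to the exocyclic enone builds the gem-dimethyl carbon C4, and cleavage of the silyl enol ether under equilibrating base should give mainly the diequatorial trans (menthone-type) ketone, so the ring-fusion centre C5 is set by thermodynamic control relative to the pulegone CH(CH3) centre; the minor cis epimer is removed by chromatography and can be re-equilibrated.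

Step 2
Reactants: 5 trans keto acetal
Product: 7 (2S,5R)-2-[4-(1,3-dioxolan-2-yl)-2-methylbutan-2-yl]-5,6-dimethylcyclohexan-1-one as a mixture of C6 epimers, via lithium enolate 6 (not isolated)
Conditions: LiN(i-Pr)2, THF, −78 °C; then MeI, −78 → 0 °C
Reagents that add atoms: iodomethane CI
Why: Kinetic enolate alkylation, in which the amide base should take a proton from the open α-CH2 and not from the α-CH next to the quaternary carbon; the new methyl-bearing centre needs no control because it becomes sp2 in step 3.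

Step 3
Reactants: 7 methyl ketone
Product: 9 (3R,6S)-6-[4-(1,3-dioxolan-2-yl)-2-methylbutan-2-yl]-2,3-dimethylcyclohex-1-en-1-yl trifluoromethanesulfonate, via potassium enolate 8 (not isolated)
Conditions: KN(SiMe3)2, THF, −78 → 0 °C; then PhNTf2, −78 → 25 °C
Reagents that add atoms: N-phenylbis(trifluoromethanesulfonimide) O=S(=O)(N(c1ccccc1)S(=O)(=O)C(F)(F)F)C(F)(F)F
Why: Enol triflate formation by O-sulfonylation of the enolate; enolisation should go to the methyl-bearing side because the other α-hydrogen is screened and its enolate would force the tertiary alkyl group into the enolate plane (allylic 1,3-strain).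

Step 4
Reactants: 9 enol triflate acetal
Product: 10 (3R,6S)-2,3-dimethyl-6-(2-methyl-5-oxopentan-2-yl)cyclohex-1-en-1-yl trifluoromethanesulfonate
Conditions: 2 M aq. HCl, THF, 40 °C
Reagents that add atoms: water O
Why: Acid-catalysed acetal hydrolysis should free the aldehyde while the acid-stable enol triflate and both stereocentres stay untouched.

Step 5
Reactants: 10 enol triflate aldehyde
Product: 11 (4aS,7R)-4,4,7,8-tetramethyl-1,2,3,4,4a,5,6,7-octahydronaphthalen-1-ol as both C1 epimers
Conditions: CrCl2 (6 equiv), NiCl2 (2 mol%), degassed DMF, 25 °C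
Reagents that add atoms: none
Why: Intramolecular Nozaki–Hiyama–Kishi reaction, in which zerovalent nickel inserts into the C–OTf bond and the derived alkenylchromium species adds to the tethered aldehyde to close ring A at the C10–C1 bond; the carbinol configuration is not controlled here and is reset in steps 6 and 7.

Step 6
Reactants: 11 allylic alcohols
Product: 12 (4aS,7R)-4,4,7,8-tetramethyl-3,4,4a,5,6,7-hexahydronaphthalen-1(2H)-one
Conditions: Dess–Martin periodinane, NaHCO3, CH2Cl2, 0 → 25 °C
Reagents that add atoms: none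
Why: Dess–Martin oxidation should converge both carbinol epimers on one enone under buffered conditions that do not enolise toward C8 or C5.

Step 7
Reactants: 12 enone
Product: 13 (1S,4aS,7R)-4,4,7,8-tetramethyl-1,2,3,4,4a,5,6,7-octahydronaphthalen-1-ol
Conditions: (R)-2-methyl-CBS-oxazaborolidine (30 mol%), BH3·SMe2, THF, −30 °C
Reagents that add atoms: none
Why: Corey–Bakshi–Shibata reduction, in which the tetrasubstituted alkenyl carbon acts as the large group and the α-CH2 as the small one, so the (R)-catalyst should give the (S)-carbinol with its OH on the face of H5 and the C8 methyl, pseudo-axial to avoid allylic strain with the vinylic methyl.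

Step 8
Reactants: 13 (S)-allylic alcohol; 14 N,N-dimethylacetamide dimethyl acetal
Product: 16 N,N-dimethyl-2-Dec-acetamide, via ketene N,O-acetal 15 (not isolated)
Conditions: 14 (5 equiv), xylenes, 140 °C, sealed tube
Reagents that add atoms: none
Why: Eschenmoser–Claisen rearrangement, whose suprafacial [3,3] shift transfers the C1–O configuration to C9, so the acetamide arm should arrive on the face that carried the hydroxyl (cis to the C8 methyl), creating the quaternary centre (R) and moving the alkene to C1=C10.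

Step 9
Reactants: 16 amide
Product: 17 2-Dec-ethan-1-ol
Conditions: LiEt3BH (3 equiv), THF, 0 → 25 °C
Reagents that add atoms: none
Why: Hydride reduction of the tertiary amide with C–N cleavage should give the primary alcohol without touching the trisubstituted alkene or any stereocentre.

Step 10
Reactants: 17 primary alcohol
Product: 18 (1R,2R,4aS)-1-(2-iodoethyl)-1,2,5,5-tetramethyl-1,2,3,4,4a,5,6,7-octahydronaphthalene
Conditions: PPh3, I2, imidazole, CH2Cl2, 0 → 25 °C
Reagents that add atoms: iodine II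
Why: Appel-type iodination through the alkoxyphosphonium salt (SN2 at a primary carbon, no stereocentre involved).

**Side-chain fragment**

Step 11
Reactants: 19 (S)-4-benzyl-3-propionyloxazolidin-2-one; 20 pent-4-enal
Product: 22 (4S)-4-benzyl-3-[(2S,3R)-3-hydroxy-2-methylhept-6-enoyl]oxazolidin-2-one, via boron enolate 21 (not isolated)
Conditions: 19, Bu2BOTf, Et3N, CH2Cl2, −78 → 0 °C; then 20, −78 → 0 °C; then pH 7 buffer, MeOH, H2O2
Reagents that add atoms: none
Why: Evans syn aldol reaction, in which the Z-boron enolate reacts through a closed chair transition state on the face left open by the benzyl group, setting the CH(CH3) centre (the future propanoate C2) and the carbinol (the future dioxane C3 before inversion) in one step.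

Step 12
Reactants: 22 aldol adduct
Product: 23 (2R,3R)-2-methylhept-6-ene-1,3-diol
Conditions: LiBH4, MeOH (1 equiv), THF, 0 °C
Reagents that add atoms: none
Why: Reductive cleavage of the N-acyl oxazolidinone by borohydride should give the primary alcohol without epimerising the α-centre and releases the recoverable auxiliary.

Step 13
Reactants: 23 diol
Product: 25 tert-butyl{[(2R,3R)-2-methyl-3-[(triethylsilyl)oxy]hept-6-en-1-yl]oxy}diphenylsilane, via mono-TBDPS ether 24 (not isolated)
Conditions: t-BuPh2SiCl (1.05 equiv), imidazole, CH2Cl2, 0 °C; then Et3SiCl, DMAP (cat.), 25 °C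
Reagents that add atoms: tert-butyl(chloro)diphenylsilane CC(C)(C)[Si](Cl)(c1ccccc1)c1ccccc1; chlorotriethylsilane CC[Si](Cl)(CC)CC
Why: Sequential silylation in one flask, the bulky chlorosilane reacting only at the primary hydroxyl and the small, selectively removable triethylsilyl group then going on the secondary one; the primary oxygen is kept at the alcohol level because a carboxyl derivative would turn the later C3 mesylate into a β-leaving group.

Step 14
Reactants: 25 bis-silyl ether
Product: 27 (4R,5R)-6-[(tert-butyldiphenylsilyl)oxy]-5-methyl-4-[(triethylsilyl)oxy]hexanal, via ozonide 26 (not isolated)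
Conditions: O3, CH2Cl2, −78 °C; then PPh3, −78 → 25 °C
Reagents that add atoms: ozone [O-][O+]=O
Why: Ozonolysis of the terminal alkene with reductive work-up should give the aldehyde one carbon shorter, with silyl ethers and stereocentres inert.

**Fragment union and end game**

Step 15
Reactants: 18 decalin ethyl iodide; 27 aldehyde
Product: 29 (2R,3R)-1-[(tert-butyldiphenylsilyl)oxy]-8-Dec-2-methyl-3-[(triethylsilyl)oxy]octan-6-ol as both C6 epimers, via alkyllithium 28 (not isolated)
Conditions: 18, t-BuLi (2.1 equiv), Et2O/pentane, −78 °C; then 27, −78 °C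
Reagents that add atoms: none
Why: Iodine–lithium exchange followed by 1,2-addition of the primary alkyllithium to the aldehyde joins the fragments at the future dioxane C6; the new carbinol needs no control because it is oxidised in step 16.

Step 16
Reactants: 29 secondary alcohols
Product: 30 (6R,7R)-8-[(tert-butyldiphenylsilyl)oxy]-1-Dec-7-methyl-6-[(triethylsilyl)oxy]octan-3-one
Conditions: Dess–Martin periodinane, NaHCO3, CH2Cl2, 0 → 25 °C
Reagents that add atoms: none
Why: Buffered Dess–Martin oxidation should give the ketone without loss of the acid-labile triethylsilyl ether.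

Step 17
Reactants: 30 ketone
Product: 31 (6R,7R)-8-[(tert-butyldiphenylsilyl)oxy]-1-Dec-6-hydroxy-7-methyloctan-3-one
Conditions: HF·pyridine, pyridine, THF, 0 °C
Reagents that add atoms: none
Why: Selective desilylation, buffered fluoride cleaving the secondary triethylsilyl ether much faster than the primary tert-butyldiphenylsilyl ether, in a medium that contains no alcohol and no strong acid, so the γ-hydroxy ketone is not trapped as a cyclic ketal and is used at once.

Step 18
Reactants: 31 γ-hydroxy ketone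
Product: 32 (2R,3R)-1-[(tert-butyldiphenylsilyl)oxy]-8-Dec-2-methyl-6-oxooctan-3-yl methanesulfonate
Conditions: MsCl, Et3N, CH2Cl2, −20 → 0 °C
Reagents that add atoms: methanesulfonyl chloride CS(=O)(=O)Cl
Why: O-Sulfonylation of the secondary alcohol (retention, the C–O bond is not touched) should drain any lactol through the open hydroxy ketone.

Step 19
Reactants: 32 mesyloxy ketone
Product: 33 (2R,3R)-1-[(tert-butyldiphenylsilyl)oxy]-8-Dec-6-hydroperoxy-6-methoxy-2-methyloctan-3-yl methanesulfonate as both C6 epimers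
Conditions: urea·H2O2 (10 equiv), 10-camphorsulfonic acid (10 mol%), MeOH, 0 → 25 °C
Reagents that add atoms: hydrogen peroxide OO; methanol CO
Why: Acid-catalysed perketalisation of the ketone in methanol (capture of the methoxy oxocarbenium ion by H2O2) should give the α-methoxy hydroperoxide, with the mesylate, silyl ether and alkene tolerating the mild non-aqueous acid; the new centre needs no control because both epimers converge in step 21.

Step 20
Reactants: 33 methoxy hydroperoxide
Product: 34 tert-butyl{(2R)-2-[(3S)-6-(2-Dec-ethyl)-6-methoxy-1,2-dioxan-3-yl]propoxy}diphenylsilane as both C6 epimers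
Conditions: KOt-Bu (1.1 equiv), 18-crown-6, THF, 0 °C
Reagents that add atoms: none
Why: Intramolecular alkylation of the hydroperoxide anion by the secondary mesylate (6-exo-tet SN2) closes the O2–C3 bond with inversion, which converts the syn aldol pair into the anti C2/C3 relationship of the target and sets dioxane C3 as S.

Step 21
Reactants: 34 6-methoxy-1,2-dioxane (either C6 epimer)
Product: 36 tert-butyl{(2R)-2-[(3S,6R)-6-(2-Dec-ethyl)-6-methyl-1,2-dioxan-3-yl]propoxy}diphenylsilane, via peroxycarbenium ion 35 (not isolated)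
Conditions: AlMe3 (4 equiv), CH2Cl2, −78 → −30 °C
Reagents that add atoms: trimethylaluminium C[Al](C)C
Why: Proposed new method: AlMe3 binds the exocyclic methoxy oxygen of either epimer, loss of the methoxyaluminate gives the planar cyclic peroxycarbenium ion C6=O1(+), and a methyl group is passed from aluminium to C6 within the ion pair, so the C6–CH3 bond forms by substitution at a peroxyketal carbon. The closest known reaction types are Lewis acid-mediated substitutions of 3-alkoxy-1,2-dioxanes and 3-alkoxy-1,2-dioxolanes by allylsilanes, silyl ketene acetals and silanes through peroxycarbenium ions, and axial C-methylation of six-membered oxocarbenium ions by AlMe3, which lactol derivatives carrying an endoperoxide are known to survive. No ring is closed or opened in this step. The new quaternary centre C6 is controlled by the existing C3 centre (1,4-induction): in the half-chair cation the C3 arm is pseudo-equatorial and methyl should enter along the axial trajectory that leads directly to the chair, which places CH3 axial and cis to the arm with the tether equatorial, the (6R) configuration. The step needs ionisation of the exocyclic C6–OCH3 bond in preference to the ring C6–O1 bond, facial selectivity at C6, and survival of the O–O bond and the ring A alkene; these should be secured by the better donor ability of the methoxy oxygen toward aluminium, by the stereoelectronic preference for axial attack, and by low temperature with excess reagent so that methyl transfer outruns alkene attack on the cation and O–O heterolysis.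

Step 22
Reactants: 36 6-methyl-1,2-dioxane silyl ether
Product: 37 (2R)-2-[(3S,6R)-6-(2-Dec-ethyl)-6-methyl-1,2-dioxan-3-yl]propan-1-ol
Conditions: HF·pyridine, pyridine, THF, 0 → 25 °C
Reagents that add atoms: none
Why: Fluoride cleavage of the silyl ether under buffered, non-basic conditions should spare the dialkyl peroxide, whose C3–H would be at risk of base-induced fragmentation.

Step 23
Reactants: 37 primary alcohol
Product: 39 mycaperoxide H, via aldehyde 38 (not isolated)
Conditions: TEMPO (20 mol%), PhI(OAc)2 (2.5 equiv), MeCN/pH 7 aqueous buffer, 25 °C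
Reagents that add atoms: water O
Why: Oxoammonium-catalysed oxidation of the primary alcohol through the aldehyde hydrate to the acid under near-neutral conditions should not epimerise C2, eliminate across C2–C3, or touch the peroxide and the trisubstituted alkene.

**Compound list**

1 | (R)-(+)-pulegone, (5R)-5-methyl-2-(propan-2-ylidene)cyclohexan-1-one | C[C@@H]1CCC(=C(C)C)C(=O)C1 | starting material
2 | 2-(2-bromoethyl)-1,3-dioxolane | BrCCC1OCCO1 | starting material
3 | [2-(1,3-dioxolan-2-yl)ethyl]magnesium bromide | Br[Mg]CCC1OCCO1 | intermediate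
4 | {[(5R)-2-[4-(1,3-dioxolan-2-yl)-2-methylbutan-2-yl]-5-methylcyclohex-1-en-1-yl]oxy}trimethylsilane | C[C@@H]1CCC(C(C)(C)CCC2OCCO2)=C(O[Si](C)(C)C)C1 | intermediate
5 | (2S,5R)-2-[4-(1,3-dioxolan-2-yl)-2-methylbutan-2-yl]-5-methylcyclohexan-1-one | C[C@@H]1CC[C@@H](C(C)(C)CCC2OCCO2)C(=O)C1 | intermediate
6 | lithium (3R,6S)-6-[4-(1,3-dioxolan-2-yl)-2-methylbutan-2-yl]-3-methylcyclohex-1-en-1-olate | C[C@@H]1CC[C@@H](C(C)(C)CCC2OCCO2)C(O[Li])=C1 | intermediate
7 | (2S,5R)-2-[4-(1,3-dioxolan-2-yl)-2-methylbutan-2-yl]-5,6-dimethylcyclohexan-1-one, both C6 epimers | C[C@@H]1CC[C@@H](C(C)(C)CCC2OCCO2)C(=O)C1C | intermediate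
8 | potassium (3R,6S)-6-[4-(1,3-dioxolan-2-yl)-2-methylbutan-2-yl]-2,3-dimethylcyclohex-1-en-1-olate | C[C@@H]1CC[C@@H](C(C)(C)CCC2OCCO2)C(O[K])=C1C | intermediate
9 | (3R,6S)-6-[4-(1,3-dioxolan-2-yl)-2-methylbutan-2-yl]-2,3-dimethylcyclohex-1-en-1-yl trifluoromethanesulfonate | C[C@@H]1CC[C@@H](C(C)(C)CCC2OCCO2)C(OS(=O)(=O)C(F)(F)F)=C1C | intermediate
10 | (3R,6S)-2,3-dimethyl-6-(2-methyl-5-oxopentan-2-yl)cyclohex-1-en-1-yl trifluoromethanesulfonate | C[C@@H]1CC[C@@H](C(C)(C)CCC=O)C(OS(=O)(=O)C(F)(F)F)=C1C | intermediate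
11 | (4aS,7R)-4,4,7,8-tetramethyl-1,2,3,4,4a,5,6,7-octahydronaphthalen-1-ol, both C1 epimers | C[C@@H]1CC[C@H]2C(C)(C)CCC(O)C2=C1C | intermediate
12 | (4aS,7R)-4,4,7,8-tetramethyl-3,4,4a,5,6,7-hexahydronaphthalen-1(2H)-one | C[C@@H]1CC[C@H]2C(C)(C)CCC(=O)C2=C1C | intermediate
13 | (1S,4aS,7R)-4,4,7,8-tetramethyl-1,2,3,4,4a,5,6,7-octahydronaphthalen-1-ol | C[C@@H]1CC[C@H]2C(C)(C)CC[C@H](O)C2=C1C | intermediate
14 | N,N-dimethylacetamide dimethyl acetal (1,1-dimethoxy-N,N-dimethylethan-1-amine) | CC(OC)(OC)N(C)C | starting material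
15 | N,N-dimethyl-1-{[(1S,4aS,7R)-4,4,7,8-tetramethyl-1,2,3,4,4a,5,6,7-octahydronaphthalen-1-yl]oxy}ethen-1-amine | C[C@@H]1CC[C@H]2C(C)(C)CC[C@H](OC(=C)N(C)C)C2=C1C | intermediate
16 | N,N-dimethyl-2-[(1R,2R,4aS)-1,2,5,5-tetramethyl-1,2,3,4,4a,5,6,7-octahydronaphthalen-1-yl]acetamide | CN(C)C(=O)C[C@@]1(C)C2=CCCC(C)(C)[C@@H]2CC[C@H]1C | intermediate
17 | 2-[(1R,2R,4aS)-1,2,5,5-tetramethyl-1,2,3,4,4a,5,6,7-octahydronaphthalen-1-yl]ethan-1-ol | OCC[C@@]1(C)C2=CCCC(C)(C)[C@@H]2CC[C@H]1C | intermediate
18 | (1R,2R,4aS)-1-(2-iodoethyl)-1,2,5,5-tetramethyl-1,2,3,4,4a,5,6,7-octahydronaphthalene | ICC[C@@]1(C)C2=CCCC(C)(C)[C@@H]2CC[C@H]1C | intermediate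
19 | (S)-4-benzyl-3-propionyloxazolidin-2-one | CCC(=O)N1[C@@H](Cc2ccccc2)COC1=O | starting material
20 | pent-4-enal | C=CCCC=O | starting material
21 | (Z)-dibutylboron enolate of 19 | C/C=C(\OB(CCCC)CCCC)N1[C@@H](Cc2ccccc2)COC1=O | intermediate
22 | (4S)-4-benzyl-3-[(2S,3R)-3-hydroxy-2-methylhept-6-enoyl]oxazolidin-2-one | C=CCC[C@@H](O)[C@H](C)C(=O)N1[C@@H](Cc2ccccc2)COC1=O | intermediate
23 | (2R,3R)-2-methylhept-6-ene-1,3-diol | C=CCC[C@@H](O)[C@H](C)CO | intermediate
24 | (2R,3R)-1-[(tert-butyldiphenylsilyl)oxy]-2-methylhept-6-en-3-ol | C=CCC[C@@H](O)[C@H](C)CO[Si](c1ccccc1)(c1ccccc1)C(C)(C)C | intermediate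
25 | tert-butyl{[(2R,3R)-2-methyl-3-[(triethylsilyl)oxy]hept-6-en-1-yl]oxy}diphenylsilane | C=CCC[C@@H](O[Si](CC)(CC)CC)[C@H](C)CO[Si](c1ccccc1)(c1ccccc1)C(C)(C)C | intermediate
26 | secondary ozonide of 25, 3-[(3R,4R)-5-[(tert-butyldiphenylsilyl)oxy]-4-methyl-3-[(triethylsilyl)oxy]pentyl]-1,2,4-trioxolane | O1OC(CC[C@@H](O[Si](CC)(CC)CC)[C@H](C)CO[Si](c2ccccc2)(c2ccccc2)C(C)(C)C)OC1 | intermediate
27 | (4R,5R)-6-[(tert-butyldiphenylsilyl)oxy]-5-methyl-4-[(triethylsilyl)oxy]hexanal | O=CCC[C@@H](O[Si](CC)(CC)CC)[C@H](C)CO[Si](c1ccccc1)(c1ccccc1)C(C)(C)C | intermediate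
28 | 2-Dec-ethyllithium | [Li]CC[C@@]1(C)C2=CCCC(C)(C)[C@@H]2CC[C@H]1C | intermediate
29 | (2R,3R)-1-[(tert-butyldiphenylsilyl)oxy]-8-Dec-2-methyl-3-[(triethylsilyl)oxy]octan-6-ol, both C6 epimers | OC(CC[C@@H](O[Si](CC)(CC)CC)[C@H](C)CO[Si](c1ccccc1)(c1ccccc1)C(C)(C)C)CC[C@@]1(C)C2=CCCC(C)(C)[C@@H]2CC[C@H]1C | intermediate
30 | (6R,7R)-8-[(tert-butyldiphenylsilyl)oxy]-1-Dec-7-methyl-6-[(triethylsilyl)oxy]octan-3-one | O=C(CC[C@@H](O[Si](CC)(CC)CC)[C@H](C)CO[Si](c1ccccc1)(c1ccccc1)C(C)(C)C)CC[C@@]1(C)C2=CCCC(C)(C)[C@@H]2CC[C@H]1C | intermediate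
31 | (6R,7R)-8-[(tert-butyldiphenylsilyl)oxy]-1-Dec-6-hydroxy-7-methyloctan-3-one | O=C(CC[C@@H](O)[C@H](C)CO[Si](c1ccccc1)(c1ccccc1)C(C)(C)C)CC[C@@]1(C)C2=CCCC(C)(C)[C@@H]2CC[C@H]1C | intermediate
32 | (2R,3R)-1-[(tert-butyldiphenylsilyl)oxy]-8-Dec-2-methyl-6-oxooctan-3-yl methanesulfonate | O=C(CC[C@@H](OS(C)(=O)=O)[C@H](C)CO[Si](c1ccccc1)(c1ccccc1)C(C)(C)C)CC[C@@]1(C)C2=CCCC(C)(C)[C@@H]2CC[C@H]1C | intermediate
33 | (2R,3R)-1-[(tert-butyldiphenylsilyl)oxy]-8-Dec-6-hydroperoxy-6-methoxy-2-methyloctan-3-yl methanesulfonate, both C6 epimers | COC(OO)(CC[C@@H](OS(C)(=O)=O)[C@H](C)CO[Si](c1ccccc1)(c1ccccc1)C(C)(C)C)CC[C@@]1(C)C2=CCCC(C)(C)[C@@H]2CC[C@H]1C | intermediate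
34 | tert-butyl{(2R)-2-[(3S)-6-(2-Dec-ethyl)-6-methoxy-1,2-dioxan-3-yl]propoxy}diphenylsilane, both C6 epimers | C[C@H](CO[Si](c1ccccc1)(c1ccccc1)C(C)(C)C)[C@@H]1CCC(OC)(CC[C@@]2(C)C3=CCCC(C)(C)[C@@H]3CC[C@H]2C)OO1 | intermediate
35 | cyclic peroxycarbenium ion (C6=O1 cation of 34 after loss of methoxide, C3 S) as its methoxytrimethylaluminate ion pair | C[C@H](CO[Si](c1ccccc1)(c1ccccc1)C(C)(C)C)[C@@H]1CCC(CC[C@@]2(C)C3=CCCC(C)(C)[C@@H]3CC[C@H]2C)=[O+]O1.CO[Al-](C)(C)C | intermediate
36 | tert-butyl{(2R)-2-[(3S,6R)-6-(2-Dec-ethyl)-6-methyl-1,2-dioxan-3-yl]propoxy}diphenylsilane | C[C@H](CO[Si](c1ccccc1)(c1ccccc1)C(C)(C)C)[C@@H]1CC[C@@](C)(CC[C@@]2(C)C3=CCCC(C)(C)[C@@H]3CC[C@H]2C)OO1 | intermediate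
37 | (2R)-2-[(3S,6R)-6-(2-Dec-ethyl)-6-methyl-1,2-dioxan-3-yl]propan-1-ol | C[C@H](CO)[C@@H]1CC[C@@](C)(CC[C@@]2(C)C3=CCCC(C)(C)[C@@H]3CC[C@H]2C)OO1 | intermediate
38 | (2S)-2-[(3S,6R)-6-(2-Dec-ethyl)-6-methyl-1,2-dioxan-3-yl]propanal | C[C@H](C=O)[C@@H]1CC[C@@](C)(CC[C@@]2(C)C3=CCCC(C)(C)[C@@H]3CC[C@H]2C)OO1 | intermediate
39 | mycaperoxide H, (2S)-2-[(3S,6R)-6-methyl-6-{2-[(1R,2R,4aS)-1,2,5,5-tetramethyl-1,2,3,4,4a,5,6,7-octahydronaphthalen-1-yl]ethyl}-1,2-dioxan-3-yl]propanoic acid | C[C@H](C(=O)O)[C@@H]1CC[C@@](C)(CC[C@@]2(C)C3=CCCC(C)(C)[C@@H]3CC[C@H]2C)OO1 | target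

**Step count and risks**

Total step count: 23. Longest linear sequence: 19 steps (steps 1–10 and 15–23, from pulegone).

Steps most likely to fail:

1. Step 21 (the new peroxyketal methylation). The peroxyketal may fail to ionise, methyl may add with poor facial selectivity at C6, the ring A alkene may capture the cation, or the organoaluminium may cleave the O–O bond. The fallback uses known chemistry and sets out from hydroxy ketone 31. Wittig methylenation (Ph3PCH3Br, KOt-Bu, excess) would give the 1,1-disubstituted alkene alcohol F1, and mesylation the alkene mesylate F2. Isayama–Mukaiyama hydroperoxysilylation (Co(acac)2, O2, Et3SiH) should oxygenate the exposed methylidene in Markovnikov fashion, in preference to the hindered ring A alkene, to give the tertiary triethylsilyl peroxide F3. Brief treatment with Bu4NF at 0 °C would free the tertiary hydroperoxide F4, and KOt-Bu with 18-crown-6 would close it onto the mesylate (6-exo-tet, inversion at C3). Because C6 is formed without control in the radical oxygenation, this would give 36 together with its C6 epimer F5, to be separated by chromatography. The route is rejoined at 36.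

2. Step 19 (perketalisation next to a leaving group). The ketone may give the dimethyl ketal or the geminal dihydroperoxide instead, or the hemiketal oxygen may displace the mesylate early to form a tetrahydrofuran. The fallback sets out from mesylate 32 and forms the C3–O bond first. Intermolecular SN2 displacement with 2-methoxyprop-2-yl hydroperoxide and CsOH·H2O in DMF (inversion) would give the secondary peroxy ketal F6. 10-Camphorsulfonic acid in MeOH would then unmask the γ-hydroperoxy ketone F7, which should close onto the ketone to the cyclic peroxy hemiketal F8 and be methylated in the same acidic methanol. The ring is thereby closed at O1–C6 instead of O2–C3, and the route is rejoined at 34.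

3. Step 5 (ring A closure). Oxidative addition at the hindered tetrasubstituted enol triflate may be sluggish, leaving time for protodemetalation or aldehyde self-condensation. The fallback sets out from triflate acetal 9 and replaces the alkenylmetal addition by a cationic alkene acylation. Formate reduction of the triflate (Pd(OAc)2, PPh3, Bu3N, HCO2H, DMF, 60 °C) would give the regiodefined trisubstituted alkene acetal F9. Aqueous acid would give the alkene aldehyde F10, Pinnick oxidation (NaClO2, NaH2PO4, 2-methyl-2-butene) the alkenoic acid F11, and (COCl)2 the acid chloride F12. With SnCl4 in CH2Cl2 at −78 °C the acylium carbon should attack C10 (six-membered closure, tertiary cation at C9), and loss of the C10 proton would give the conjugated enone. The route is rejoined at 12.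

**Further compounds**

F1 | step 21 | (2R,3R)-1-[(tert-butyldiphenylsilyl)oxy]-8-Dec-2-methyl-6-methylideneoctan-3-ol | C=C(CC[C@@H](O)[C@H](C)CO[Si](c1ccccc1)(c1ccccc1)C(C)(C)C)CC[C@@]1(C)C2=CCCC(C)(C)[C@@H]2CC[C@H]1C
F2 | step 21 | (2R,3R)-1-[(tert-butyldiphenylsilyl)oxy]-8-Dec-2-methyl-6-methylideneoctan-3-yl methanesulfonate | C=C(CC[C@@H](OS(C)(=O)=O)[C@H](C)CO[Si](c1ccccc1)(c1ccccc1)C(C)(C)C)CC[C@@]1(C)C2=CCCC(C)(C)[C@@H]2CC[C@H]1C
F3 | step 21 | (2R,3R)-1-[(tert-butyldiphenylsilyl)oxy]-8-Dec-2,6-dimethyl-6-[(triethylsilyl)peroxy]octan-3-yl methanesulfonate, both C6 epimers | CC(OO[Si](CC)(CC)CC)(CC[C@@H](OS(C)(=O)=O)[C@H](C)CO[Si](c1ccccc1)(c1ccccc1)C(C)(C)C)CC[C@@]1(C)C2=CCCC(C)(C)[C@@H]2CC[C@H]1C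
F4 | step 21 | (2R,3R)-1-[(tert-butyldiphenylsilyl)oxy]-8-Dec-6-hydroperoxy-2,6-dimethyloctan-3-yl methanesulfonate, both C6 epimers | CC(OO)(CC[C@@H](OS(C)(=O)=O)[C@H](C)CO[Si](c1ccccc1)(c1ccccc1)C(C)(C)C)CC[C@@]1(C)C2=CCCC(C)(C)[C@@H]2CC[C@H]1C
F5 | step 21 | tert-butyl{(2R)-2-[(3S,6S)-6-(2-Dec-ethyl)-6-methyl-1,2-dioxan-3-yl]propoxy}diphenylsilane (C6 epimer of 36) | C[C@H](CO[Si](c1ccccc1)(c1ccccc1)C(C)(C)C)[C@@H]1CC[C@](C)(CC[C@@]2(C)C3=CCCC(C)(C)[C@@H]3CC[C@H]2C)OO1
F6 | step 19 | (6S,7R)-8-[(tert-butyldiphenylsilyl)oxy]-1-Dec-6-[(2-methoxypropan-2-yl)peroxy]-7-methyloctan-3-one | C[C@H](CO[Si](c1ccccc1)(c1ccccc1)C(C)(C)C)[C@@H](OOC(C)(C)OC)CCC(=O)CC[C@@]1(C)C2=CCCC(C)(C)[C@@H]2CC[C@H]1C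
F7 | step 19 | (6S,7R)-8-[(tert-butyldiphenylsilyl)oxy]-1-Dec-6-hydroperoxy-7-methyloctan-3-one | C[C@H](CO[Si](c1ccccc1)(c1ccccc1)C(C)(C)C)[C@@H](OO)CCC(=O)CC[C@@]1(C)C2=CCCC(C)(C)[C@@H]2CC[C@H]1C
F8 | step 19 | (6S)-6-[(2R)-1-[(tert-butyldiphenylsilyl)oxy]propan-2-yl]-3-(2-Dec-ethyl)-1,2-dioxan-3-ol (cyclic peroxy hemiketal, both C3 epimers) | C[C@H](CO[Si](c1ccccc1)(c1ccccc1)C(C)(C)C)[C@@H]1CCC(O)(CC[C@@]2(C)C3=CCCC(C)(C)[C@@H]3CC[C@H]2C)OO1
F9 | step 5 | 2-{3-[(1R,4R)-3,4-dimethylcyclohex-2-en-1-yl]-3-methylbutyl}-1,3-dioxolane | C[C@@H]1CC[C@@H](C(C)(C)CCC2OCCO2)C=C1C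
F10 | step 5 | 4-[(1R,4R)-3,4-dimethylcyclohex-2-en-1-yl]-4-methylpentanal | C[C@@H]1CC[C@@H](C(C)(C)CCC=O)C=C1C
F11 | step 5 | 4-[(1R,4R)-3,4-dimethylcyclohex-2-en-1-yl]-4-methylpentanoic acid | C[C@@H]1CC[C@@H](C(C)(C)CCC(=O)O)C=C1C
F12 | step 5 | 4-[(1R,4R)-3,4-dimethylcyclohex-2-en-1-yl]-4-methylpentanoyl chloride | C[C@@H]1CC[C@@H](C(C)(C)CCC(Cl)=O)C=C1C
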